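**Plan**

- Retrosynthesis (target ring: C1 carries CH2OBz, C2 is the vinyl CH, C3 carries OBz, C4 to C6 carry OH): both benzoates come off, the C3 ester by a Mitsunobu inversion; CH2O goes back to an ethyl ester and the C4 carbinol to a ketone; then C2–C3 and C5–C6 are cut together.
- Enabling feature: C3–C4–C5 is a dihydroxyacetone unit, so a C4 ketone makes C3 and C5 nucleophilic; C2, C6 and the CH2O carbon all sit on C1 as the three carbonyl carbons of ethyl diformylacetate (C2 and C6 are its two CHO carbons).
- Forward: one [3+3] annulation of 2,2-dimethyl-1,3-dioxan-5-one with ethyl diformylacetate closes the carbocycle as the second ring of a 2,4-dioxabicyclo[3.3.1]non-6-en-9-one; the acetonide across O3 and O5 makes C3 and C5 bridgeheads, so the product cannot enolise or aromatise.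
- Then: directed reduction at C4, silylation of O4 and O6, ester to CH2OH, removal of the bridge, double benzoylation, desilylation.
- Stereochemistry: C5 and C6 from (R)-proline in the ring-closing aldol; C4 relayed from the C6 hydroxyl; C3 held cis to C5 by the bridge and inverted when it is benzoylated.

Key step: step 1

Remark on the chemistry: 2 is drawn as the dialdehyde but exists mainly as its enol, and its two formyl carbons are equivalent until one has reacted; 1, 2 and (R)-proline are taken as commercial. Bicycle numbering C5/C9/C1/C8 corresponds to target ring C3/C4/C5/C6.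

**Step 1**
Reactants: 1 2,2-dimethyl-1,3-dioxan-5-one; 2 ethyl 2-formyl-3-oxopropanoate
Product: 4 ethyl (1R,5S,8S)-8-hydroxy-3,3-dimethyl-9-oxo-2,4-dioxabicyclo[3.3.1]non-6-ene-7-carboxylate, via alkylidene keto aldehyde 3 (not isolated)
Conditions: (R)-proline (30 mol %), DMSO, rt; 2 (1.0 equiv) added slowly to 1 (1.5 equiv)
Reagents that add atoms: none
Why: Proposed new method: the proline enamine of 1 attacks one of the two equivalent formyl carbons of 2 (free or as its proline vinylogous amide/iminium) and water is lost across the acidic methine, giving the alkylidene 3, whose ring C–H is alpha to the ketone and vinylogous to formyl and ester and therefore epimerises, as does its C=C geometry by amine addition–elimination. The enamine then re-forms on the other alpha carbon and closes onto the remaining formyl group in a 6-(enolendo)-exo-trig aldol, which makes the carbocycle (formal [3+3], dioxanone C4 and C6 to the two formyl carbons) as the second ring of the 2,4-dioxabicyclo[3.3.1]nonane. The closest known reaction types are the Stork–Lawton alpha,alpha'-annulation of the pyrrolidine enamine of 1 with 2-(bromomethyl)acrylates, amine-catalysed Michael–aldol [3+3] annulations of cyclic ketones with enals, and the proline-catalysed aldol of 1 with aldehydes. Stereocontrol: the bridge forces the two C–O bridgeheads cis; the Houk–List transition state (aldehyde oxygen hydrogen-bonded to the carboxylic acid, hence gauche to the iminium carbon) puts the new hydroxyl axial on the carbocycle and anti to the dioxane oxygens; only the epimer of 3 whose arm lies on the acid face of the (R)-proline enamine can close, so C1, C5 and C8 of the bicycle are expected as (1R,5S,8S) by dynamic kinetic resolution, the (R) catalyst being the one this model calls for. The step needs C–C closure without later loss of water: after the first condensation the central carbon has no hydrogen and both ketone alpha carbons are bridgeheads, so 4 can neither dehydrate, epimerise nor aromatise to a gallate as an unbridged dihydroxyacetone would, and closure through oxygen to a pyranol is reversible and should drain into 4.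

**Step 2**
Reactants: 4 ethyl (1R,5S,8S)-8-hydroxy-3,3-dimethyl-9-oxo-2,4-dioxabicyclo[3.3.1]non-6-ene-7-carboxylate
Product: 5 ethyl (1R,5S,8S,9S)-8,9-dihydroxy-3,3-dimethyl-2,4-dioxabicyclo[3.3.1]non-6-ene-7-carboxylate
Conditions: Me4NBH(OAc)3, MeCN/AcOH (1:1), −30 → −20 °C; aq. potassium sodium tartrate
Reagents that add atoms: none
Why: Evans–Saksena hydroxyl-directed reduction, in which the axial C8 hydroxyl binds boron and delivers hydride to the ketone face it overhangs, so the new C9 hydroxyl should point to the side of the dioxane oxygens (1,3-anti diol, 9S) while enoate and acetonide are untouched.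

**Step 3**
Reactants: 5 ethyl (1R,5S,8S,9S)-8,9-dihydroxy-3,3-dimethyl-2,4-dioxabicyclo[3.3.1]non-6-ene-7-carboxylate
Product: 6 ethyl (1R,5S,8S,9S)-8,9-bis[(tert-butyldimethylsilyl)oxy]-3,3-dimethyl-2,4-dioxabicyclo[3.3.1]non-6-ene-7-carboxylate
Conditions: TBSOTf (3 equiv), 2,6-lutidine, CH2Cl2, 0 °C → rt
Reagents that add atoms: tert-butyldimethylsilyl triflate, CC(C)(C)[Si](C)(C)OS(=O)(=O)C(F)(F)F
Why: Silyl ether formation with a silyl triflate and a hindered base covers both secondary hydroxyls in either order without touching a stereocentre, and these ethers later shield the ring C5 hydroxyl in step 6.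

**Step 4**
Reactants: 6 ethyl (1R,5S,8S,9S)-8,9-bis[(tert-butyldimethylsilyl)oxy]-3,3-dimethyl-2,4-dioxabicyclo[3.3.1]non-6-ene-7-carboxylate
Product: 7 [(1R,5S,8S,9S)-8,9-bis[(tert-butyldimethylsilyl)oxy]-3,3-dimethyl-2,4-dioxabicyclo[3.3.1]non-6-en-7-yl]methanol
Conditions: iBu2AlH (3.5 equiv), CH2Cl2, −78 → −20 °C; aq. potassium sodium tartrate
Reagents that add atoms: none
Why: 1,2-Reduction of a conjugated ester to the allylic alcohol with an aluminium hydride, to which silyl ethers and the ketal are inert; no stereocentre is formed.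

**Step 5**
Reactants: 7 [(1R,5S,8S,9S)-8,9-bis[(tert-butyldimethylsilyl)oxy]-3,3-dimethyl-2,4-dioxabicyclo[3.3.1]non-6-en-7-yl]methanol
Product: 8 (1R,2S,3S,6S)-2,6-bis[(tert-butyldimethylsilyl)oxy]-5-(hydroxymethyl)cyclohex-4-ene-1,3-diol
Conditions: pyridinium p-toluenesulfonate (cat.), MeOH, rt
Reagents that add atoms: none
Why: Acid-catalysed transketalisation (acetonide cleavage) should open the strained bridging 1,3-dioxane under conditions that leave secondary silyl ethers in place; no stereocentre changes.

**Step 6**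
Reactants: 8 (1R,2S,3S,6S)-2,6-bis[(tert-butyldimethylsilyl)oxy]-5-(hydroxymethyl)cyclohex-4-ene-1,3-diol
Product: 10 [(3R,4R,5R,6S)-3-(benzoyloxy)-4,6-bis[(tert-butyldimethylsilyl)oxy]-5-hydroxycyclohex-1-en-1-yl]methyl benzoate, via primary monobenzoate 9 (not isolated)
Conditions: PhCO2H, PPh3, DIAD (2.6 equiv each), toluene, 0 °C → rt
Reagents that add atoms: benzoic acid, O=C(O)c1ccccc1
Why: Double Mitsunobu esterification, in which the primary allylic alcohol reacts first (9) and the secondary allylic C3 hydroxyl is then displaced by benzoate with SN2 inversion (3S to 3R), turning the cis relation imposed by the bridge into the trans C3 benzoate of the target, while the C5 hydroxyl between two silyloxy carbons should stay free.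

**Step 7**
Reactants: 10 [(3R,4R,5R,6S)-3-(benzoyloxy)-4,6-bis[(tert-butyldimethylsilyl)oxy]-5-hydroxycyclohex-1-en-1-yl]methyl benzoate
Product: 11 [(3R,4R,5R,6S)-3-(benzoyloxy)-4,5,6-trihydroxycyclohex-1-en-1-yl]methyl benzoate
Conditions: HF·pyridine, pyridine/THF, 0 °C → rt
Reagents that add atoms: none
Why: Fluoride-mediated desilylation under buffered, mildly acidic conditions removes both silyl ethers without cleaving or shifting either benzoate and touches no stereocentre.

**Compound list**

1 | 2,2-dimethyl-1,3-dioxan-5-one | CC1(C)OCC(=O)CO1 | starting material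
2 | ethyl 2-formyl-3-oxopropanoate (ethyl diformylacetate) | CCOC(=O)C(C=O)C=O | starting material
3 | ethyl 3-(2,2-dimethyl-5-oxo-1,3-dioxan-4-yl)-2-formylprop-2-enoate (ring CH and C=C geometry labile) | CCOC(=O)C(C=O)=CC1OC(C)(C)OCC1=O | intermediate (not isolated)
4 | ethyl (1R,5S,8S)-8-hydroxy-3,3-dimethyl-9-oxo-2,4-dioxabicyclo[3.3.1]non-6-ene-7-carboxylate | CCOC(=O)C1=C[C@@H]2OC(C)(C)O[C@@H](C2=O)[C@H]1O | intermediate
5 | ethyl (1R,5S,8S,9S)-8,9-dihydroxy-3,3-dimethyl-2,4-dioxabicyclo[3.3.1]non-6-ene-7-carboxylate | CCOC(=O)C1=C[C@@H]2OC(C)(C)O[C@@H]([C@H]2O)[C@H]1O | intermediate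
6 | ethyl (1R,5S,8S,9S)-8,9-bis[(tert-butyldimethylsilyl)oxy]-3,3-dimethyl-2,4-dioxabicyclo[3.3.1]non-6-ene-7-carboxylate | CCOC(=O)C1=C[C@@H]2OC(C)(C)O[C@@H]([C@H]2O[Si](C)(C)C(C)(C)C)[C@H]1O[Si](C)(C)C(C)(C)C | intermediate
7 | [(1R,5S,8S,9S)-8,9-bis[(tert-butyldimethylsilyl)oxy]-3,3-dimethyl-2,4-dioxabicyclo[3.3.1]non-6-en-7-yl]methanol | OCC1=C[C@@H]2OC(C)(C)O[C@@H]([C@H]2O[Si](C)(C)C(C)(C)C)[C@H]1O[Si](C)(C)C(C)(C)C | intermediate
8 | (1R,2S,3S,6S)-2,6-bis[(tert-butyldimethylsilyl)oxy]-5-(hydroxymethyl)cyclohex-4-ene-1,3-diol | OCC1=C[C@H](O)[C@H](O[Si](C)(C)C(C)(C)C)[C@H](O)[C@H]1O[Si](C)(C)C(C)(C)C | intermediate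
9 | [(3S,4S,5R,6S)-4,6-bis[(tert-butyldimethylsilyl)oxy]-3,5-dihydroxycyclohex-1-en-1-yl]methyl benzoate | O=C(OCC1=C[C@H](O)[C@H](O[Si](C)(C)C(C)(C)C)[C@H](O)[C@H]1O[Si](C)(C)C(C)(C)C)c1ccccc1 | intermediate (not isolated)
10 | [(3R,4R,5R,6S)-3-(benzoyloxy)-4,6-bis[(tert-butyldimethylsilyl)oxy]-5-hydroxycyclohex-1-en-1-yl]methyl benzoate | O=C(OCC1=C[C@@H](OC(=O)c2ccccc2)[C@H](O[Si](C)(C)C(C)(C)C)[C@H](O)[C@H]1O[Si](C)(C)C(C)(C)C)c1ccccc1 | intermediate
11 | [(3R,4R,5R,6S)-3-(benzoyloxy)-4,5,6-trihydroxycyclohex-1-en-1-yl]methyl benzoate | O=C(OCC1=C[C@@H](OC(=O)c2ccccc2)[C@H](O)[C@H](O)[C@H]1O)c1ccccc1 | target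

Total step count: 7. Longest linear sequence: 7 steps (1 or 2 to 11).

**Steps most likely to fail**

Step 1 (proposed new method). The amine may be held back by 2 as a vinylogous amide, the open intermediate may close through oxygen to a pyranol, or the ring-closing aldol may discriminate poorly between the two faces. The fallback uses known chemistry (stoichiometric enamine annulation of the Stork–Lawton kind, then enzymatic resolution instead of asymmetric amine catalysis); it sets out from 1 and 2 and comes back to the route at 4. Compound 1 is condensed with pyrrolidine (toluene, reflux, water separator) to the enamine 1-(2,2-dimethyl-4H-1,3-dioxin-5-yl)pyrrolidine F1, and 2 is O-ethylated with HC(OEt)3 (100 °C, ethanol distilled off) to ethyl 3-ethoxy-2-formylprop-2-enoate F2. F1 and F2 are combined in MeCN (0 °C → rt): addition–elimination at the ethoxymethylene carbon, proton shift to the enamine of the other alpha carbon, then intramolecular enamine aldol onto the formyl group. Aqueous AcOH/NaOAc hydrolyses the iminium and should give racemic material, that is 4 together with its enantiomer ethyl (1S,5R,8R)-8-hydroxy-3,3-dimethyl-9-oxo-2,4-dioxabicyclo[3.3.1]non-6-ene-7-carboxylate F3. A lipase picked by screening (Candida antarctica lipase B or Burkholderia cepacia lipase, vinyl acetate, tBuOMe, rt) is to acetylate F3 to ethyl (1S,5R,8R)-8-acetoxy-3,3-dimethyl-9-oxo-2,4-dioxabicyclo[3.3.1]non-6-ene-7-carboxylate F4 and leave 4, which is separated by chromatography and enters step 2.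

Step 6. Inversion at the hindered allylic carbinol may be incomplete, the activated alcohol may eliminate or suffer allylic transposition, or the C5 hydroxyl may be esterified. The fallback replaces SN2 inversion by oxidation and hydroxyl-directed reduction; it sets out from 8 and comes back at 10. Compound 8 is benzoylated at the primary hydroxyl only (BzCl 1.05 equiv, 2,4,6-collidine, CH2Cl2, −40 °C) to give 9, now isolated. MnO2 (CH2Cl2, rt) oxidises its allylic C3 hydroxyl to the enone [(4R,5R,6S)-4,6-bis[(tert-butyldimethylsilyl)oxy]-5-hydroxy-3-oxocyclohex-1-en-1-yl]methyl benzoate F5. Me4NBH(OAc)3 (MeCN/AcOH, −30 °C), directed by the free C5 hydroxyl, should reduce the enone 1,2 from the C5–OH face to the 3,5-anti diol [(3R,4S,5R,6S)-4,6-bis[(tert-butyldimethylsilyl)oxy]-3,5-dihydroxycyclohex-1-en-1-yl]methyl benzoate F6. BzCl/pyridine (CH2Cl2, 0 °C) then esterifies the less hindered allylic C3 hydroxyl to give 10.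

Step 2. Undirected hydride attack from the open dioxane face may compete with intramolecular delivery and give the C9 epimer. The fallback is an Evans–Tishchenko reduction, which has no free hydride in solution; it sets out from 4 and comes back at 5. With SmI2 (0.3 equiv) and acetaldehyde (6 equiv) in THF at −10 °C, the hemiacetal on O8 transfers hydride within a samarium chelate and should give the anti diol monoester ethyl (1S,5S,8S,9S)-8-acetoxy-9-hydroxy-3,3-dimethyl-2,4-dioxabicyclo[3.3.1]non-6-ene-7-carboxylate F7. K2CO3 in EtOH at 0 °C removes the acetate and gives 5.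

**Further compounds**

F1 | step 1 | 1-(2,2-dimethyl-4H-1,3-dioxin-5-yl)pyrrolidine | CC1(C)OCC(N2CCCC2)=CO1
F2 | step 1 | ethyl 3-ethoxy-2-formylprop-2-enoate | CCOC=C(C=O)C(=O)OCC
F3 | step 1 | ethyl (1S,5R,8R)-8-hydroxy-3,3-dimethyl-9-oxo-2,4-dioxabicyclo[3.3.1]non-6-ene-7-carboxylate | CCOC(=O)C1=C[C@H]2OC(C)(C)O[C@H](C2=O)[C@@H]1O
F4 | step 1 | ethyl (1S,5R,8R)-8-acetoxy-3,3-dimethyl-9-oxo-2,4-dioxabicyclo[3.3.1]non-6-ene-7-carboxylate | CCOC(=O)C1=C[C@H]2OC(C)(C)O[C@H](C2=O)[C@@H]1OC(C)=O
F5 | step 6 | [(4R,5R,6S)-4,6-bis[(tert-butyldimethylsilyl)oxy]-5-hydroxy-3-oxocyclohex-1-en-1-yl]methyl benzoate | O=C(OCC1=CC(=O)[C@H](O[Si](C)(C)C(C)(C)C)[C@H](O)[C@H]1O[Si](C)(C)C(C)(C)C)c1ccccc1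
F6 | step 6 | [(3R,4S,5R,6S)-4,6-bis[(tert-butyldimethylsilyl)oxy]-3,5-dihydroxycyclohex-1-en-1-yl]methyl benzoate | O=C(OCC1=C[C@@H](O)[C@H](O[Si](C)(C)C(C)(C)C)[C@H](O)[C@H]1O[Si](C)(C)C(C)(C)C)c1ccccc1
F7 | step 2 | ethyl (1S,5S,8S,9S)-8-acetoxy-9-hydroxy-3,3-dimethyl-2,4-dioxabicyclo[3.3.1]non-6-ene-7-carboxylate | CCOC(=O)C1=C[C@@H]2OC(C)(C)O[C@@H]([C@H]2O)[C@H]1OC(C)=O
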